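**Retrosynthetic overview**
- Kadsurenin D (12) is a bicyclo[3.2.1]oct-3-ene-2,8-dione. The strategy rests on its six-membered ring C1–C2(=O)–C3(OMe)=C4–C5–C8(=O), which is a dearomatized 2-alkyl-4,5-dimethoxyphenol: the allyl-bearing bridgehead C5 is an electrophilic α-carbon and the bridgehead C1 a nucleophilic α-carbon of the C8 ketone.
- Last disconnections, both in one flask: allyl–C5 (Hosomi–Sakurai allylation of the cation of p-quinone monoketal 9) and C1–C7 (capture of a 3,4-dimethoxybenzyl cation). The second bond closes the cyclopentanone C1–C7–C6–C5–C8.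
- Ketal 9 comes from phenol 8 by oxidative dearomatization. The side chain is joined to the arene at C5–C6 by Pd-catalysed α-arylation (3 + 4), and C6 is set by dynamic kinetic asymmetric hydrogenation of ketone 5.
- Ring order: the arene of 3,4-dimethoxyphenol (1) is carried through as the future six-membered ring; the five-membered ring is closed last.

Key step: step 8

Remark (assumptions): atom labels C1–C8 are those of the bicyclic core of 12 and are used for the same atoms in its precursors. The carbinol carbon C7 of 6–9 is ionized in step 8, so only C6 needs absolute control. The (R),(R) antipode of the Ru catalyst in step 4 is taken to give S carbinols, as it does with simple aryl alkyl ketones.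

**Step 1**
Reactants: 1 3,4-dimethoxyphenol
Product: 2 2-bromo-4,5-dimethoxyphenol
Conditions: NBS (1.0 equiv), CH2Cl2, −20 → 0 °C
Reagents that add atoms: N-bromosuccinimide, O=C1CCC(=O)N1Br
Why: Electrophilic aromatic bromination of the activated phenol should go to the ring carbon ortho to the hydroxyl and para to a methoxy group, because the other ortho site is flanked by two oxygen substituents.

**Step 2**
Reactants: 2 2-bromo-4,5-dimethoxyphenol
Product: 3 1-(benzyloxy)-2-bromo-4,5-dimethoxybenzene
Conditions: BnBr (1.1 equiv), K2CO3 (1.5 equiv), acetone, reflux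
Reagents that add atoms: benzyl bromide, BrCc1ccccc1
Why: Williamson etherification of the phenoxide masks the acidic OH for the strongly basic coupling, hydrogenation and methylation steps that follow.

**Step 3**
Reactants: 3 1-(benzyloxy)-2-bromo-4,5-dimethoxybenzene; 4 1-(3,4-dimethoxyphenyl)propan-1-one
Product: 5 racemic 2-[2-(benzyloxy)-4,5-dimethoxyphenyl]-1-(3,4-dimethoxyphenyl)propan-1-one
Conditions: Pd(OAc)2 (2 mol%), [HP(t-Bu)3]BF4 (4 mol%), NaOt-Bu (2.2 equiv), toluene, 70 °C
Reagents that add atoms: none
Why: Palladium-catalysed ketone α-arylation (oxidative addition of zerovalent palladium into the C–Br bond, enolate exchange, reductive elimination) is established for propiophenones and should stop at monoarylation because the product has a hindered tertiary α-carbon; it forms the C5–C6 bond, with C6 still racemic.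

**Step 4**
Reactants: 5 racemic 2-[2-(benzyloxy)-4,5-dimethoxyphenyl]-1-(3,4-dimethoxyphenyl)propan-1-one
Product: 6 (1S,2S)-2-[2-(benzyloxy)-4,5-dimethoxyphenyl]-1-(3,4-dimethoxyphenyl)propan-1-ol
Conditions: RuCl2[(R)-xylbinap][(R)-daipen] (0.5 mol%), KOt-Bu (0.2 equiv), H2 (10 atm), i-PrOH/toluene, 25 °C
Reagents that add atoms: none
Why: Asymmetric hydrogenation with a divalent ruthenium diphosphine/diamine catalyst under base, run as a dynamic kinetic resolution: the doubly activated α-stereocentre should epimerize through the potassium enolate faster than the carbonyl is reduced, and the catalyst should reduce the (S)-ketone preferentially to the like (1S,2S) alcohol, so the catalyst sets C6 (and the sacrificial C7).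

**Step 5**
Reactants: 6 (1S,2S)-2-[2-(benzyloxy)-4,5-dimethoxyphenyl]-1-(3,4-dimethoxyphenyl)propan-1-ol
Product: 7 1-(benzyloxy)-2-[(1S,2S)-1-(3,4-dimethoxyphenyl)-1-methoxypropan-2-yl]-4,5-dimethoxybenzene
Conditions: NaH (1.5 equiv), MeI (2 equiv), THF, 0 °C → rt
Reagents that add atoms: iodomethane, CI
Why: Williamson methylation of the sodium alkoxide turns the carbinol into a benzylic methyl ether that cannot interfere in the oxidation of step 7 and serves as the leaving group at C7 in step 8; no stereocentre is touched.

**Step 6**
Reactants: 7 1-(benzyloxy)-2-[(1S,2S)-1-(3,4-dimethoxyphenyl)-1-methoxypropan-2-yl]-4,5-dimethoxybenzene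
Product: 8 2-[(1S,2S)-1-(3,4-dimethoxyphenyl)-1-methoxypropan-2-yl]-4,5-dimethoxyphenol
Conditions: H2 (1 atm), 10% Pd/C, EtOAc, rt
Reagents that add atoms: none
Why: Heterogeneous hydrogenolysis under neutral, acid-free conditions should cleave the aryl benzyl ether much faster than the secondary benzylic methyl ether, which needs acid activation to be lost.

**Step 7**
Reactants: 8 2-[(1S,2S)-1-(3,4-dimethoxyphenyl)-1-methoxypropan-2-yl]-4,5-dimethoxyphenol
Product: 9 2-[(1S,2S)-1-(3,4-dimethoxyphenyl)-1-methoxypropan-2-yl]-4,4,5-trimethoxycyclohexa-2,5-dien-1-one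
Conditions: PhI(OAc)2 (1.05 equiv), MeOH, 0 °C; then aq NaHCO3
Reagents that add atoms: methanol, CO
Why: Oxidative dearomatization of a p-methoxyphenol with a trivalent iodine reagent: methanol should add at the methoxy-bearing carbon para to the phenol oxygen (C3) to give the p-quinone monoketal, leaving the non-phenolic dimethoxyphenyl ring and the side-chain stereocentres untouched.

**Step 8**
Reactants: 9 2-[(1S,2S)-1-(3,4-dimethoxyphenyl)-1-methoxypropan-2-yl]-4,4,5-trimethoxycyclohexa-2,5-dien-1-one; 10 allyltrimethylsilane
Product: 12 Kadsurenin D, via C5-allyl dienone 11 (not isolated)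
Conditions: 10 (1.5 equiv), Me3SiOTf (0.3 equiv), 2,6-di-tert-butyl-4-methylpyridine (0.2 equiv), CH2Cl2, −78 °C, then −78 → −30 °C; Et3N, then aq NaHCO3
Reagents that add atoms: none
Why: Proposed new method: the silyl triflate should ionize the C3 dimethyl ketal of 9 before the less labile benzylic ether, giving a methoxy-stabilized cation whose only electrophilic α-carbon is the alkyl-bearing C5 (C1 is the electron-rich β-carbon of the C2 enol ether), and the allylsilane should add there in a Hosomi–Sakurai allylation with loss of silicon to give the non-enolizable dienone 11; on warming, the C7 methyl ether ionizes to the 3,4-dimethoxybenzyl cation, C1 captures it, and methoxytrimethylsilane takes the methyl group of the resulting C2 oxocarbenium ion as dimethyl ether, which returns the silyl triflate and leaves the 2,8-dione. The closest known reaction type is the acid-promoted stepwise cationic (5+2) cycloaddition of p-quinone monoketals with (E)-propenylarenes, which passes through the same dienone/benzylic-cation pair and ends with the same C1–C7 closure, together with the Hosomi–Sakurai allylation of quinone-monoketal cations at the carbon α to the carbonyl. The only ring closed is the cyclopentanone C1–C7–C6–C5–C8, by a 5-exo-trig attack in which the nucleophilic C1=C2 bond stays exocyclic to the new ring. C5 is set by 1,2-induction from C6: with C6–H in the ring plane next to the C8 carbonyl (A1,3 minimum) the CH(OMe)Ar group covers one face of C5, so the silane should enter past the methyl group, which places that methyl endo (towards the C2–C4 bridge) after closure. C7 should then form with the aryl group exo (towards C8, trans to the methyl), and C1 is dictated by the bridge. The step needs ketal-before-ether ionization, C5 regiochemistry and C- over O-closure, which rest on the greater lability of the ketal, on the deactivation of C1 by the C2 methoxy group, and on kinetic control at low temperature with a hindered base that keeps protic acid away.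

**Compound list**
1 | 3,4-dimethoxyphenol | COc1ccc(O)cc1OC | starting material
2 | 2-bromo-4,5-dimethoxyphenol | COc1cc(Br)c(O)cc1OC | intermediate
3 | 1-(benzyloxy)-2-bromo-4,5-dimethoxybenzene | COc1cc(Br)c(OCc2ccccc2)cc1OC | intermediate
4 | 1-(3,4-dimethoxyphenyl)propan-1-one | CCC(=O)c1ccc(OC)c(OC)c1 | starting material
5 | racemic 2-[2-(benzyloxy)-4,5-dimethoxyphenyl]-1-(3,4-dimethoxyphenyl)propan-1-one | CC(c1cc(OC)c(OC)cc1OCc1ccccc1)C(=O)c1ccc(OC)c(OC)c1 | intermediate
6 | (1S,2S)-2-[2-(benzyloxy)-4,5-dimethoxyphenyl]-1-(3,4-dimethoxyphenyl)propan-1-ol | C[C@@H](c1cc(OC)c(OC)cc1OCc1ccccc1)[C@H](O)c1ccc(OC)c(OC)c1 | intermediate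
7 | 1-(benzyloxy)-2-[(1S,2S)-1-(3,4-dimethoxyphenyl)-1-methoxypropan-2-yl]-4,5-dimethoxybenzene | C[C@@H](c1cc(OC)c(OC)cc1OCc1ccccc1)[C@H](OC)c1ccc(OC)c(OC)c1 | intermediate
8 | 2-[(1S,2S)-1-(3,4-dimethoxyphenyl)-1-methoxypropan-2-yl]-4,5-dimethoxyphenol | C[C@@H](c1cc(OC)c(OC)cc1O)[C@H](OC)c1ccc(OC)c(OC)c1 | intermediate
9 | 2-[(1S,2S)-1-(3,4-dimethoxyphenyl)-1-methoxypropan-2-yl]-4,4,5-trimethoxycyclohexa-2,5-dien-1-one | O=C1C=C(OC)C(OC)(OC)C=C1[C@H](C)[C@H](OC)c1ccc(OC)c(OC)c1 | intermediate
10 | allyltrimethylsilane | C=CC[Si](C)(C)C | starting material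
11 | (6S)-6-allyl-6-[(1S,2S)-1-(3,4-dimethoxyphenyl)-1-methoxypropan-2-yl]-3,4-dimethoxycyclohexa-2,4-dien-1-one (C5-allyl dienone, not isolated) | C=CC[C@@]1(C=C(OC)C(OC)=CC1=O)[C@H](C)[C@H](OC)c1ccc(OC)c(OC)c1 | intermediate
12 | Kadsurenin D, (1S,5S,6R,7R)-5-allyl-7-(3,4-dimethoxyphenyl)-3-methoxy-6-methylbicyclo[3.2.1]oct-3-ene-2,8-dione (7-aryl exo, 6-methyl endo) | C=CC[C@]12C=C(OC)C(=O)[C@H](C1=O)[C@H](c1ccc(OC)c(OC)c1)[C@H]2C | target

Total step count: 8
Longest linear sequence: 8 steps (1 → 12); 4 enters at step 3 and 10 at step 8.

**Steps most likely to fail**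

1. Step 8 (proposed new method). Several processes can divert the cascade:
- the C5 cation may be captured by the pendant dimethoxyphenyl ring (spiro-annulation), or the silane may add at C3 instead of the congested C5;
- facial discrimination at C5 may be low, because the controlling centre C6 lies outside the ring;
- dienone 11 may shift its allyl group to oxygen by a [3,3] process, or dimerize, before C7 ionizes;
- the C7 cation may close on the C8 oxygen, or the bicycle may reopen under acid and drift to the hydrobenzofuranone.

2. Step 4. Enolization of the hindered ketone may be slower than its reduction, or the catalyst may discriminate poorly between two bulky aryl-bearing flanks, so that the configuration at C6 is set incompletely.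

Fallback, setting out from 5 and returning at 6: substrate-controlled reduction with LiBH(s-Bu)3 (THF, −78 °C) should give the racemic like alcohol F1. Steglich esterification with (S)-2-methoxy-2-phenylacetic acid (DCC, DMAP) should give two diastereomeric esters, the (1S,2S)-alcohol ester F2 and the (1R,2R)-alcohol ester F3, to be separated by chromatography or crystallization. Saponification of F2 (LiOH, THF/H2O) should release 6.

3. Step 3. Oxidative addition into the electron-rich, ortho-alkoxylated C–Br bond may be slow, leaving room for hydrodebromination of 3 and aldol self-condensation of 4 under the strongly basic conditions.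

Fallback with reversed polarity, setting out from 3 and 4 and returning at 5: α-bromination of 4 (CuBr2, EtOAc/CHCl3, reflux) should give 2-bromo-1-(3,4-dimethoxyphenyl)propan-1-one F4. Magnesium insertion into 3 in the presence of LiCl and ZnCl2 (THF) should give [2-(benzyloxy)-4,5-dimethoxyphenyl]zinc chloride F5. Nickel-catalysed Negishi coupling of F4 with F5 (NiCl2(MeOCH2CH2OMe), pybox ligand, THF/DME, −30 °C → rt), a known arylation of secondary α-bromo ketones, should give 5 without a strong base.

**Further compounds**
F1 | step 4 | racemic like alcohol (6 and its enantiomer) | C[C@@H](c1cc(OC)c(OC)cc1OCc1ccccc1)[C@H](O)c1ccc(OC)c(OC)c1.C[C@H](c1cc(OC)c(OC)cc1OCc1ccccc1)[C@@H](O)c1ccc(OC)c(OC)c1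
F2 | step 4 | (1S,2S)-2-[2-(benzyloxy)-4,5-dimethoxyphenyl]-1-(3,4-dimethoxyphenyl)propyl (S)-2-methoxy-2-phenylacetate | C[C@@H](c1cc(OC)c(OC)cc1OCc1ccccc1)[C@H](OC(=O)[C@@H](OC)c1ccccc1)c1ccc(OC)c(OC)c1
F3 | step 4 | (1R,2R)-2-[2-(benzyloxy)-4,5-dimethoxyphenyl]-1-(3,4-dimethoxyphenyl)propyl (S)-2-methoxy-2-phenylacetate | C[C@H](c1cc(OC)c(OC)cc1OCc1ccccc1)[C@@H](OC(=O)[C@@H](OC)c1ccccc1)c1ccc(OC)c(OC)c1
F4 | step 3 | racemic 2-bromo-1-(3,4-dimethoxyphenyl)propan-1-one | CC(Br)C(=O)c1ccc(OC)c(OC)c1
F5 | step 3 | [2-(benzyloxy)-4,5-dimethoxyphenyl]zinc chloride | COc1cc([Zn]Cl)c(OCc2ccccc2)cc1OC
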